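**Plan**

1. Target numbering: C1 = CMe2, C2 = CHBr, C3 = alkylidene ring carbon, C4 = allylic CHCl, C5 = CH2, C6 = CHCl beside C1, C7 = vinylic CH, C8 = CH2Br. Retrosynthetic cuts, in order: C8–Br (Appel); C4–Cl together with the exocyclic C3=C7 bond (vinylogous chlorination of a C4=C3–C7=C8–OEt diene); C2–Br (anti SE2′ from a C4 stannane); C3–C7 (Suzuki).
2. The ring is then cut at C3. The sp2 carbon C3 lying between C2 and C4 is a one-carbon insert, removed as dibromocarbene; the C4–O bond goes back to water. What remains is a cyclopentene (C1, C2, C4, C5, C6) that already carries the neopentyl C6–Cl, a bond easier to make by SN2 on a five-membered ring than on a cyclohexane.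
3. Forward: dione → CBS mono-reduction → invertive chlorination on the cyclopentane → enol triflate → cyclopentene → CBr2 adduct → silver-assisted expansion to the six-membered 2-bromocyclohexenol → side chain and the three remaining C–halogen bonds.
4. Stereochemistry: C6 from the CBS reduction followed by SN2 inversion. The C4 carbinol centre made in the ring expansion is relayed to C2 by three stereospecific events (Mitsunobu inversion, Pd-stannylation with inversion, anti SE2′ bromination). C4–Cl comes from axial attack trans to the other two halogens. The Z alkene comes from the s-trans alkoxydiene.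
5. Direct 1,4-addition of Br2 to a C2=C3–C7=C8 diene is avoided: its s-trans conformer would give the E-alkylidene, and C2 would be uncontrolled.

Key step: step 6

Remark: water capture in step 6 is assumed to occur mainly anti to the ring chloride (trans alcohol 12); this is a substrate bias only and is treated as a risk below.

**Route**

Step 1
Reactants: 1 2,2-dimethylcyclopentane-1,3-dione
Product: 2 (R)-3-hydroxy-2,2-dimethylcyclopentan-1-one
Conditions: (S)-Me-CBS (10 mol%), BH3·SMe2 (0.6 equiv), THF, −30 °C
Reagents that add atoms: none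
Why: Corey–Bakshi–Shibata reduction; the two carbonyls are homotopic, and with the quaternary carbon as the large group the catalyst should give the (R)-carbinol (same sense as acetophenone to (R)-1-phenylethanol), while sub-stoichiometric borane limits diol formation.

Step 2
Reactants: 2 (R)-3-hydroxy-2,2-dimethylcyclopentan-1-one
Product: 3 (S)-3-chloro-2,2-dimethylcyclopentan-1-one
Conditions: PPh3, CCl4, MeCN, 60 °C
Reagents that add atoms: tetrachloromethane ClC(Cl)(Cl)Cl
Why: Appel reaction; chloride displaces the alkoxyphosphonium group by SN2 with inversion, fixing C6 as S; Appel conditions chlorinate neopentyl alcohols without rearrangement, the quaternary neighbour has no hydrogen to lose, and the β-carbonyl disfavours ionisation.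

Step 3
Reactants: 3 (S)-3-chloro-2,2-dimethylcyclopentan-1-one
Product: 5 (S)-4-chloro-5,5-dimethylcyclopent-1-en-1-yl trifluoromethanesulfonate, via lithium enolate 4 (not isolated)
Conditions: LiHMDS, THF, −78 °C; then PhNTf2, −78 to 0 °C
Reagents that add atoms: N-phenylbis(trifluoromethanesulfonimide) O=S(=O)(N(c1ccccc1)S(=O)(=O)C(F)(F)F)C(F)(F)F
Why: Enol triflate formation; deprotonation can occur only at the CH2 α-carbon because the other α-carbon is quaternary, and O-sulfonylation of the kinetic enolate leaves the remote C–Cl centre untouched.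

Step 4
Reactants: 5 (S)-4-chloro-5,5-dimethylcyclopent-1-en-1-yl trifluoromethanesulfonate
Product: 6 (S)-4-chloro-3,3-dimethylcyclopent-1-ene
Conditions: Pd(OAc)2 (cat.), PPh3, HCO2H, Bu3N, DMF, 60 °C; extracted into pentane and used as solution
Reagents that add atoms: none
Why: Palladium-catalysed formate reduction of an enol triflate (oxidative addition, formate-to-hydride exchange, reductive elimination) replaces OTf by H without touching the unactivated secondary chloride or its stereocentre.

Step 5
Reactants: 6 (S)-4-chloro-3,3-dimethylcyclopent-1-ene; 7 bromoform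
Product: 9 (1S,3S,5S)-6,6-dibromo-3-chloro-2,2-dimethylbicyclo[3.1.0]hexane, via dibromocarbene 8 (not isolated)
Conditions: KOtBu, pentane, −10 to 0 °C; used crude and cold
Reagents that add atoms: none
Why: α-Elimination of bromoform gives dibromocarbene, which adds to the alkene in a concerted cis [2+1] cycloaddition; approach anti to chlorine is expected, but the two cyclopropane stereocentres are temporary and either face leads to the same cation in step 6.

Step 6
Reactants: 9 (1S,3S,5S)-6,6-dibromo-3-chloro-2,2-dimethylbicyclo[3.1.0]hexane; 10 water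
Product: 12 (1S,5S)-2-bromo-5-chloro-4,4-dimethylcyclohex-2-en-1-ol, via 2-bromocyclohexenyl cation 11 (not isolated)
Conditions: AgNO3 (2 equiv), acetone–H2O 4:1, 20 °C, dark
Reagents that add atoms: none
Why: Silver(I) pulls off the endo bromide while the fused cyclopropane bond opens in a disrotatory 2π-electrocyclic sense, the known silver-promoted cyclopropyl-to-allyl ring expansion of dibromocarbene adducts of cyclopentenes, giving the cis 2-bromoallyl cation 11 spanning C2–C3–C4. The six-membered ring therefore arises by electrocyclic opening of the cyclopropane, driven by strain release, and not by a ring-closing bond formation; the only new σ-bond is C4–O. Water attacks C4 because the other terminus C2 is flanked by the quaternary C1, which leaves the vinyl bromide on C3 and the ring alkene at C2=C3. The new carbinol centre is under substrate control: attack on the half-chair cation anti to the C6–Cl bond should favour the trans (1S,5S) alcohol. The step needs C4-over-C2 regioselectivity, secured by the neopentyl shielding, and a usable facial preference, which is the less certain point.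

Step 7
Reactants: 12 (1S,5S)-2-bromo-5-chloro-4,4-dimethylcyclohex-2-en-1-ol; 13 (E)-2-(2-ethoxyethenyl)-4,4,5,5-tetramethyl-1,3,2-dioxaborolane
Product: 14 (1S,5S)-5-chloro-2-[(E)-2-ethoxyethenyl]-4,4-dimethylcyclohex-2-en-1-ol
Conditions: Pd(dppf)Cl2 (5 mol%), K3PO4, THF–H2O, 50 °C
Reagents that add atoms: none
Why: Suzuki–Miyaura coupling of the alkenyl bromide with the alkenyl boronate proceeds with retention at both alkenes and tolerates the free alcohol and the alkyl chloride; the 1-ethoxydiene brings in C7 and C8 and polarises the diene for the two later halogenations.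

Step 8
Reactants: 14 (1S,5S)-5-chloro-2-[(E)-2-ethoxyethenyl]-4,4-dimethylcyclohex-2-en-1-ol
Product: 15 (1R,5S)-5-chloro-2-[(E)-2-ethoxyethenyl]-4,4-dimethylcyclohex-2-en-1-yl acetate
Conditions: AcOH, PPh3, DIAD, THF, 0 °C
Reagents that add atoms: acetic acid CC(=O)O
Why: Mitsunobu reaction; acetate displaces the activated allylic oxygen by SN2 with inversion, giving the acetate cis to the ring chloride that step 9 requires, while SN2′ attack at C2 is blocked by the adjacent quaternary carbon.

Step 9
Reactants: 15 (1R,5S)-5-chloro-2-[(E)-2-ethoxyethenyl]-4,4-dimethylcyclohex-2-en-1-yl acetate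
Product: 16 tributyl{(1S,5S)-5-chloro-2-[(E)-2-ethoxyethenyl]-4,4-dimethylcyclohex-2-en-1-yl}stannane
Conditions: Bu3SnAlEt2 (preformed in THF), Pd(PPh3)4 (5 mol%), THF, −20 to 0 °C; used crude
Reagents that add atoms: (tributylstannyl)diethylalane CCCC[Sn](CCCC)(CCCC)[Al](CC)CC
Why: Palladium-catalysed stannylation of an allylic acetate; Pd(0) ionises the acetate with inversion, the stannyl group passes from aluminium to palladium and is delivered from the metal face to the less hindered allyl terminus C4, so tin ends up trans to the ring chloride (net inversion).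

Step 10
Reactants: 16 tributyl{(1S,5S)-5-chloro-2-[(E)-2-ethoxyethenyl]-4,4-dimethylcyclohex-2-en-1-yl}stannane
Product: 17 (4S,6R)-6-bromo-4-chloro-1-[(E)-2-ethoxyethenyl]-5,5-dimethylcyclohex-1-ene
Conditions: NBS (1.0 equiv), CH2Cl2, −78 °C
Reagents that add atoms: N-bromosuccinimide O=C1CCC(=O)N1Br
Why: SE2′ bromodestannylation; electrophilic bromine attacks C2, which is both the γ-carbon of the allylstannane and the remote terminus of the alkoxydiene, anti to the C–Sn bond, so the ring alkene moves to C3=C4 and the C2 bromide is set cis to the C6 chloride by relay from the C4 centre of step 6.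

Step 11
Reactants: 17 (4S,6R)-6-bromo-4-chloro-1-[(E)-2-ethoxyethenyl]-5,5-dimethylcyclohex-1-ene; 10 water
Product: 18 (2Z)-2-[(2S,4S,6S)-2-bromo-4,6-dichloro-3,3-dimethylcyclohexylidene]acetaldehyde
Conditions: NCS (1.05 equiv), THF–H2O 10:1, −20 °C
Reagents that add atoms: N-chlorosuccinimide O=C1CCC(=O)N1Cl
Why: Vinylogous (γ) chlorination of a 1-alkoxy-1,3-diene; NCS attacks the remote diene terminus C4 by chair-like axial approach on the face away from the axial methyl, placing chlorine trans to the other two halogens; reaction through the s-trans diene puts C8 cis to C2 (Z), and water converts the enol-ether carbon into the aldehyde.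

Step 12
Reactants: 18 (2Z)-2-[(2S,4S,6S)-2-bromo-4,6-dichloro-3,3-dimethylcyclohexylidene]acetaldehyde
Product: 19 (2Z)-2-[(2S,4S,6S)-2-bromo-4,6-dichloro-3,3-dimethylcyclohexylidene]ethan-1-ol
Conditions: DIBAL-H, CH2Cl2, −78 °C; Rochelle salt work-up
Reagents that add atoms: none
Why: 1,2-Reduction of the enal by DIBAL-H at low temperature gives the primary allylic alcohol without disturbing the alkene geometry or the allylic halides.

Step 13
Reactants: 19 (2Z)-2-[(2S,4S,6S)-2-bromo-4,6-dichloro-3,3-dimethylcyclohexylidene]ethan-1-ol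
Product: 20 (2S,3Z,4S,6S)-2-bromo-3-(2-bromoethylidene)-4,6-dichloro-1,1-dimethylcyclohexane
Conditions: CBr4, PPh3 (added last, in portions), CH2Cl2, 0 °C
Reagents that add atoms: tetrabromomethane BrC(Br)(Br)Br
Why: Appel bromination; bromide displaces the primary allylic alkoxyphosphonium group by SN2 at C8, leaving the alkene geometry and the three ring stereocentres untouched.

**Compound list**

1 | 2,2-dimethylcyclopentane-1,3-dione | CC1(C)C(=O)CCC1=O | starting material
2 | (R)-3-hydroxy-2,2-dimethylcyclopentan-1-one | CC1(C)C(=O)CC[C@H]1O | intermediate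
3 | (S)-3-chloro-2,2-dimethylcyclopentan-1-one | CC1(C)C(=O)CC[C@@H]1Cl | intermediate
4 | lithium (S)-4-chloro-5,5-dimethylcyclopent-1-en-1-olate (not isolated) | [Li+].CC1(C)C([O-])=CC[C@@H]1Cl | intermediate
5 | (S)-4-chloro-5,5-dimethylcyclopent-1-en-1-yl trifluoromethanesulfonate | CC1(C)C(OS(=O)(=O)C(F)(F)F)=CC[C@@H]1Cl | intermediate
6 | (S)-4-chloro-3,3-dimethylcyclopent-1-ene | CC1(C)C=CC[C@@H]1Cl | intermediate
7 | bromoform | BrC(Br)Br | starting material
8 | dibromocarbene (not isolated) | Br[C]Br | intermediate
9 | (1S,3S,5S)-6,6-dibromo-3-chloro-2,2-dimethylbicyclo[3.1.0]hexane (CBr2 bridge anti to Cl) | CC1(C)[C@H]2C(Br)(Br)[C@H]2C[C@@H]1Cl | intermediate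
10 | water | O | starting material
11 | (5S)-2-bromo-5-chloro-4,4-dimethylcyclohex-2-en-1-ylium, allyl cation (not isolated) | CC1(C)C=C(Br)[CH+]C[C@@H]1Cl | intermediate
12 | (1S,5S)-2-bromo-5-chloro-4,4-dimethylcyclohex-2-en-1-ol | CC1(C)C=C(Br)[C@@H](O)C[C@@H]1Cl | intermediate
13 | (E)-2-(2-ethoxyethenyl)-4,4,5,5-tetramethyl-1,3,2-dioxaborolane | CCO/C=C/B1OC(C)(C)C(C)(C)O1 | starting material
14 | (1S,5S)-5-chloro-2-[(E)-2-ethoxyethenyl]-4,4-dimethylcyclohex-2-en-1-ol | CC1(C)C=C(/C=C/OCC)[C@@H](O)C[C@@H]1Cl | intermediate
15 | (1R,5S)-5-chloro-2-[(E)-2-ethoxyethenyl]-4,4-dimethylcyclohex-2-en-1-yl acetate | CC1(C)C=C(/C=C/OCC)[C@H](OC(C)=O)C[C@@H]1Cl | intermediate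
16 | tributyl{(1S,5S)-5-chloro-2-[(E)-2-ethoxyethenyl]-4,4-dimethylcyclohex-2-en-1-yl}stannane | CC1(C)C=C(/C=C/OCC)[C@@H]([Sn](CCCC)(CCCC)CCCC)C[C@@H]1Cl | intermediate
17 | (4S,6R)-6-bromo-4-chloro-1-[(E)-2-ethoxyethenyl]-5,5-dimethylcyclohex-1-ene | CC1(C)[C@H](Br)C(/C=C/OCC)=CC[C@@H]1Cl | intermediate
18 | (2Z)-2-[(2S,4S,6S)-2-bromo-4,6-dichloro-3,3-dimethylcyclohexylidene]acetaldehyde | CC1(C)[C@H](Br)/C(=C\C=O)[C@@H](Cl)C[C@@H]1Cl | intermediate
19 | (2Z)-2-[(2S,4S,6S)-2-bromo-4,6-dichloro-3,3-dimethylcyclohexylidene]ethan-1-ol | CC1(C)[C@H](Br)/C(=C\CO)[C@@H](Cl)C[C@@H]1Cl | intermediate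
20 | (2S,3Z,4S,6S)-2-bromo-3-(2-bromoethylidene)-4,6-dichloro-1,1-dimethylcyclohexane | CC1(C)[C@H](Br)/C(=C\CBr)[C@@H](Cl)C[C@@H]1Cl | target

**Step count and risks**

Total step count: 13. Longest linear sequence: 13 steps (1 to 20).

Steps most likely to fail:

Step 11. The chlorination can go wrong as a process in three ways: attack at the enol-ether carbon C7 instead of the remote terminus C4, reaction through the s-cis diene (E-alkylidene), and drift of alkene geometry in the γ-halo enal before reduction. The fallback sets out from 12 and avoids any aldehyde. Suzuki coupling with vinylboronic acid pinacol ester gives (1S,5S)-5-chloro-2-ethenyl-4,4-dimethylcyclohex-2-en-1-ol F1. Mitsunobu acetylation as in step 8 gives (1R,5S)-5-chloro-2-ethenyl-4,4-dimethylcyclohex-2-en-1-yl acetate F2. Stannylation as in step 9 gives tributyl[(1S,5S)-5-chloro-2-ethenyl-4,4-dimethylcyclohex-2-en-1-yl]stannane F3. NBS as in step 10 gives (4S,6R)-6-bromo-4-chloro-1-ethenyl-5,5-dimethylcyclohex-1-ene F4. Ionic 1,4-dichlorination of this diene (Et4NCl3, CH2Cl2, −78 °C) should give (2S,3Z,4S,6S)-2-bromo-4,6-dichloro-3-(2-chloroethylidene)-1,1-dimethylcyclohexane F5; because both new halogens are chlorine, their placement cannot be interchanged. Finkelstein exchange (NaBr, acetone) at the primary allylic chloride alone then rejoins the route at 20.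

Step 6. The planar cation may be captured by water with little facial preference, so that the C4 epimers form together and the chirality relay to C2 is diluted. The fallback sets out from 12 (taken as the epimer mixture) and replaces substrate control by reagent control. Oxidation (MnO2, CH2Cl2) converges both epimers on (5S)-2-bromo-5-chloro-4,4-dimethylcyclohex-2-en-1-one F6. CBS reduction ((S)-Me-CBS, BH3·SMe2) of this α-bromoenone gives the single cis alcohol (1R,5S)-2-bromo-5-chloro-4,4-dimethylcyclohex-2-en-1-ol F7. Suzuki coupling with 13 gives (1R,5S)-5-chloro-2-[(E)-2-ethoxyethenyl]-4,4-dimethylcyclohex-2-en-1-ol F8. Plain acetylation with retention (Ac2O, pyridine, DMAP) rejoins the route at 15.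

Step 2. SN2 displacement at the neopentyl carbinol may be too slow, letting elimination towards the ring CH2 or methyl migration take over. The fallback sets out from 2 and separates activation from displacement. Tf2O and pyridine in CH2Cl2 at −40 °C give (R)-2,2-dimethyl-3-oxocyclopentyl trifluoromethanesulfonate F9. A soluble chloride (Bu4NCl, toluene, 0 °C) then displaces the isolated triflate with inversion and rejoins the route at 3.

Further compounds
F1 | step 11 | (1S,5S)-5-chloro-2-ethenyl-4,4-dimethylcyclohex-2-en-1-ol | CC1(C)C=C(C=C)[C@@H](O)C[C@@H]1Cl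
F2 | step 11 | (1R,5S)-5-chloro-2-ethenyl-4,4-dimethylcyclohex-2-en-1-yl acetate | CC1(C)C=C(C=C)[C@H](OC(C)=O)C[C@@H]1Cl
F3 | step 11 | tributyl[(1S,5S)-5-chloro-2-ethenyl-4,4-dimethylcyclohex-2-en-1-yl]stannane | CC1(C)C=C(C=C)[C@@H]([Sn](CCCC)(CCCC)CCCC)C[C@@H]1Cl
F4 | step 11 | (4S,6R)-6-bromo-4-chloro-1-ethenyl-5,5-dimethylcyclohex-1-ene | CC1(C)[C@H](Br)C(C=C)=CC[C@@H]1Cl
F5 | step 11 | (2S,3Z,4S,6S)-2-bromo-4,6-dichloro-3-(2-chloroethylidene)-1,1-dimethylcyclohexane | CC1(C)[C@H](Br)/C(=C\CCl)[C@@H](Cl)C[C@@H]1Cl
F6 | step 6 | (5S)-2-bromo-5-chloro-4,4-dimethylcyclohex-2-en-1-one | CC1(C)C=C(Br)C(=O)C[C@@H]1Cl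
F7 | step 6 | (1R,5S)-2-bromo-5-chloro-4,4-dimethylcyclohex-2-en-1-ol | CC1(C)C=C(Br)[C@H](O)C[C@@H]1Cl
F8 | step 6 | (1R,5S)-5-chloro-2-[(E)-2-ethoxyethenyl]-4,4-dimethylcyclohex-2-en-1-ol | CC1(C)C=C(/C=C/OCC)[C@H](O)C[C@@H]1Cl
F9 | step 2 | (R)-2,2-dimethyl-3-oxocyclopentyl trifluoromethanesulfonate | CC1(C)C(=O)CC[C@H]1OS(=O)(=O)C(F)(F)F
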